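**Plan**
- Retrosynthetic cuts, in order: the formyl C=O (back to the methyl of an isopropenyl group), the angelate C–O, the side-chain carbinol C–H (back to the aryl methyl ketone), the acetate C–O, then the C2–C3 ring bond together with the alkenyl C–CH3 bond (back to an aryloxyallene aldehyde and Me2Zn), and finally allene ← propargyl ether ← phenol O–C bond.
- Forward: the benzene ring is bought; O-propargylation, allene formation and release of the aldehyde follow; the dihydrofuran ring, the only ring built, closes in step 5; acetate, carbinol, angelate and formyl group are then installed in that order.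
- Enabling feature: in the dihydrofuran ring the array O–C3–C2–C(=CH2) is a cis homoallylic alcohol whose C2 also carries the ring oxygen O1. C2, the alkenyl carbon and the =CH2 carbon are therefore the three carbons of an allene bound to the phenol oxygen, and C3 is the carbon of an ortho-formyl group.
- Stereochemistry: C2 and C3 (cis, 2S,3S) come from the nickelacycle (relative) and the chiral ligand (absolute) in step 5. The side-chain (R)-carbinol comes from catalyst-controlled Noyori transfer hydrogenation in step 7. The (Z)-alkene of the ester comes from angelic acid.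

Key step: step 5

Assumption: compound 1 (a salbutamol intermediate) is taken as purchasable; the ligand antipode in step 5 that leads to the (2S,3S) series has to be fixed by a first screen, and the (R)-ligand is written as the working choice.

**Step 1**
Reactants: 1 1-[4-hydroxy-3-(hydroxymethyl)phenyl]ethan-1-one; 2 propargyl bromide (3-bromoprop-1-yne)
Product: 3 1-[3-(hydroxymethyl)-4-(prop-2-yn-1-yloxy)phenyl]ethan-1-one
Conditions: K2CO3 (1.5 equiv), acetone, 55 °C
Reagents that add atoms: none
Why: Williamson ether synthesis; K2CO3 deprotonates only the phenol (acidified by the para-acetyl group), so O-propargylation should occur there and leave the benzylic alcohol free.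

**Step 2**
Reactants: 3 1-[3-(hydroxymethyl)-4-(prop-2-yn-1-yloxy)phenyl]ethan-1-one
Product: 4 1-[3-({[tert-butyl(dimethyl)silyl]oxy}methyl)-4-(prop-2-yn-1-yloxy)phenyl]ethan-1-one
Conditions: TBSCl (1.2 equiv), imidazole (2 equiv), CH2Cl2, 0 °C to rt
Reagents that add atoms: tert-butyldimethylsilyl chloride, CC(C)(C)[Si](C)(C)Cl
Why: Silyl ether formation masks the benzylic alcohol, whose alkoxide could otherwise add to the allene made in step 3 and close a seven-membered ring.

**Step 3**
Reactants: 4 1-[3-({[tert-butyl(dimethyl)silyl]oxy}methyl)-4-(prop-2-yn-1-yloxy)phenyl]ethan-1-one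
Product: 5 1-[3-({[tert-butyl(dimethyl)silyl]oxy}methyl)-4-(propa-1,2-dien-1-yloxy)phenyl]ethan-1-one
Conditions: t-BuOK (1.6 equiv), THF, −20 to 0 °C, 30 min; aq. NH4Cl
Reagents that add atoms: none
Why: Base-mediated propargyl-to-allenyl isomerization of an aryl propargyl ether, the standard entry to aryloxyallenes; the first equivalent of base holds the ketone as its enolate (which also blocks self-condensation), and low temperature with short contact should prevent onward isomerization to the 1-propynyl ether.

**Step 4**
Reactants: 5 1-[3-({[tert-butyl(dimethyl)silyl]oxy}methyl)-4-(propa-1,2-dien-1-yloxy)phenyl]ethan-1-one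
Product: 7 5-acetyl-2-(propa-1,2-dien-1-yloxy)benzaldehyde, via allenyloxy benzyl alcohol 6 (not isolated)
Conditions: TBAF (1.1 equiv), THF, 0 °C; NaHCO3 work-up, crude dried over K2CO3; then activated MnO2 (15 equiv), CH2Cl2, rt
Reagents that add atoms: none
Why: Fluoride desilylation followed by MnO2 oxidation of the activated benzylic alcohol; the free alcohol 6 is not stored because traces of acid would close it onto the allenyl ether as a cyclic vinyl acetal, and neutral MnO2 should leave allene and ketone untouched.

**Step 5**
Reactants: 7 5-acetyl-2-(propa-1,2-dien-1-yloxy)benzaldehyde; 8 dimethylzinc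
Product: 10 1-[(2S,3S)-3-hydroxy-2-(prop-1-en-2-yl)-2,3-dihydro-1-benzofuran-5-yl]ethan-1-one, via methylzinc alkoxide 9 (not isolated)
Conditions: Ni(cod)2 (10 mol %), (R)-SIPHOS-PE (spirobiindane-7,7'-diyl N,N-bis[(R)-1-phenylethyl]phosphoramidite, 12 mol %), Me2Zn (2.5 equiv), THF, 0 °C, slow addition of 7; aq. NH4Cl
Reagents that add atoms: none
Why: Proposed new method: zerovalent nickel carrying the chiral phosphoramidite binds the aldehyde and the oxygen-substituted C=C of the allene and undergoes oxidative cyclization, which forms the C2–C3 bond and a five-membered oxanickelacycle (Ni–O at C3, Ni–C at the alkenyl carbon, exocyclic =CH2); Me2Zn then transfers methyl to nickel (zinc going to the C3 oxygen) and C(sp2)–CH3 reductive elimination gives the isopropenyl group and returns zerovalent nickel. The closest known reaction types are the Ni(cod)2-catalysed alkylative cyclization of allenyl aldehydes with organozincs, which gives cis-2-alkenyl cycloalkanols, and the phosphoramidite-controlled enantioselective nickel-catalysed alkylative coupling of alkynes, aldehydes and Me2Zn; new here are the aryloxy-substituted allene and enantiocontrol in the allene series. The dihydrofuran ring closes in a 5-exo mode (aldehyde carbon onto the proximal allene carbon across the C3a–C7a–O1 tether) and is cis-fused to the nickelacycle. The cis relation of C2 and C3 follows from that metallacycle, because the C3 oxygen and the alkenyl carbon on C2 are bound to the same nickel atom, and the absolute configuration of both centres is fixed in the same event by the ligand, which selects the aldehyde face. The step needs reaction at the aldehyde and not at the aryl methyl ketone (only the ortho-formyl group can reach the allene, and aldehydes enter oxidative cyclization far faster), bond formation at the proximal and not the central allene carbon (central attack would give a six-membered chromene; the known intramolecular organozinc variant reacts at the proximal carbon), and methyl transfer through nickel faster than direct addition of Me2Zn to the aldehyde or beta-aryloxide loss from the alkenylnickel species (helped by slow addition of 7 and low temperature).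

**Step 6**
Reactants: 10 1-[(2S,3S)-3-hydroxy-2-(prop-1-en-2-yl)-2,3-dihydro-1-benzofuran-5-yl]ethan-1-one
Product: 11 (2S,3S)-5-acetyl-2-(prop-1-en-2-yl)-2,3-dihydro-1-benzofuran-3-yl acetate
Conditions: Ac2O (1.5 equiv), pyridine (3 equiv), DMAP (5 mol %), CH2Cl2, 0 °C
Reagents that add atoms: acetic anhydride, CC(=O)OC(C)=O
Why: DMAP-catalysed O-acylation of the secondary benzylic alcohol with retention at C3; the weak base and low temperature should avoid loss of acetic acid towards the aromatic benzofuran.

**Step 7**
Reactants: 11 (2S,3S)-5-acetyl-2-(prop-1-en-2-yl)-2,3-dihydro-1-benzofuran-3-yl acetate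
Product: 12 (2S,3S)-5-[(1R)-1-hydroxyethyl]-2-(prop-1-en-2-yl)-2,3-dihydro-1-benzofuran-3-yl acetate
Conditions: RuCl(p-cymene)[(R,R)-TsDPEN] (2 mol %), HCO2H–Et3N (5:2), EtOAc, 30 °C
Reagents that add atoms: none
Why: Noyori asymmetric transfer hydrogenation of the aryl methyl ketone; the (R,R)-catalyst should deliver hydride to the Si face and give the (R)-carbinol under catalyst control (the ring stereocentres are remote), while the acetate and the isopropenyl group are inert to the ruthenium hydride.

**Step 8**
Reactants: 12 (2S,3S)-5-[(1R)-1-hydroxyethyl]-2-(prop-1-en-2-yl)-2,3-dihydro-1-benzofuran-3-yl acetate; 13 angelic acid ((2Z)-2-methylbut-2-enoic acid)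
Product: 14 (1R)-1-[(2S,3S)-3-acetoxy-2-(prop-1-en-2-yl)-2,3-dihydro-1-benzofuran-5-yl]ethyl (2Z)-2-methylbut-2-enoate
Conditions: 13 (3 equiv), 2,4,6-trichlorobenzoyl chloride (3 equiv), Et3N (3.5 equiv), toluene, rt, 2 h; then 12, toluene, 75 °C (no DMAP)
Reagents that add atoms: none
Why: Yamaguchi-type mixed-anhydride esterification; acyl transfer to oxygen leaves the (R)-carbinol centre untouched, and thermal transfer without a nucleophilic catalyst should keep the (Z)-geometry of the angeloyl group.

**Step 9**
Reactants: 14 (1R)-1-[(2S,3S)-3-acetoxy-2-(prop-1-en-2-yl)-2,3-dihydro-1-benzofuran-5-yl]ethyl (2Z)-2-methylbut-2-enoate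
Product: 16 (1R)-1-[(2S,3S)-3-acetoxy-2-(3-oxoprop-1-en-2-yl)-2,3-dihydro-1-benzofuran-5-yl]ethyl (2Z)-2-methylbut-2-enoate (target), via allylic alcohol 15 (not isolated)
Conditions: SeO2 (0.3 equiv), t-BuOOH (3 equiv, in decane), CH2Cl2, rt; aq. Na2S2O3 wash; then activated MnO2 (15 equiv), CH2Cl2, rt
Reagents that add atoms: tert-butyl hydroperoxide, CC(C)(C)OO; selenium dioxide, O=[Se]=O (relays the oxygen atom)
Why: Riley-type SeO2 allylic oxidation (ene reaction at the terminal CH2, then [2,3]-shift) should functionalise the methyl group of the 1,1-disubstituted alkene in preference to the tertiary C2–H and the electron-poor angelate, and MnO2 then converges any alcohol/aldehyde mixture on the enal without touching the esters or the stereocentres.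

**Compound list**
1 | 1-[4-hydroxy-3-(hydroxymethyl)phenyl]ethan-1-one | CC(=O)c1ccc(O)c(CO)c1 | starting material
2 | propargyl bromide (3-bromoprop-1-yne) | C#CCBr | starting material
3 | 1-[3-(hydroxymethyl)-4-(prop-2-yn-1-yloxy)phenyl]ethan-1-one | CC(=O)c1ccc(OCC#C)c(CO)c1 | intermediate
4 | 1-[3-({[tert-butyl(dimethyl)silyl]oxy}methyl)-4-(prop-2-yn-1-yloxy)phenyl]ethan-1-one | CC(=O)c1ccc(OCC#C)c(CO[Si](C)(C)C(C)(C)C)c1 | intermediate
5 | 1-[3-({[tert-butyl(dimethyl)silyl]oxy}methyl)-4-(propa-1,2-dien-1-yloxy)phenyl]ethan-1-one | CC(=O)c1ccc(OC=C=C)c(CO[Si](C)(C)C(C)(C)C)c1 | intermediate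
6 | 1-[3-(hydroxymethyl)-4-(propa-1,2-dien-1-yloxy)phenyl]ethan-1-one (allenyloxy benzyl alcohol, not isolated) | CC(=O)c1ccc(OC=C=C)c(CO)c1 | intermediate
7 | 5-acetyl-2-(propa-1,2-dien-1-yloxy)benzaldehyde | CC(=O)c1ccc(OC=C=C)c(C=O)c1 | intermediate
8 | dimethylzinc | C[Zn]C | starting material
9 | methylzinc alkoxide of 10 (not isolated) | C=C(C)[C@@H]1Oc2ccc(C(C)=O)cc2[C@@H]1O[Zn]C | intermediate
10 | 1-[(2S,3S)-3-hydroxy-2-(prop-1-en-2-yl)-2,3-dihydro-1-benzofuran-5-yl]ethan-1-one | C=C(C)[C@@H]1Oc2ccc(C(C)=O)cc2[C@@H]1O | intermediate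
11 | (2S,3S)-5-acetyl-2-(prop-1-en-2-yl)-2,3-dihydro-1-benzofuran-3-yl acetate | C=C(C)[C@@H]1Oc2ccc(C(C)=O)cc2[C@@H]1OC(C)=O | intermediate
12 | (2S,3S)-5-[(1R)-1-hydroxyethyl]-2-(prop-1-en-2-yl)-2,3-dihydro-1-benzofuran-3-yl acetate | C=C(C)[C@@H]1Oc2ccc([C@@H](C)O)cc2[C@@H]1OC(C)=O | intermediate
13 | angelic acid ((2Z)-2-methylbut-2-enoic acid) | C/C=C(/C)C(=O)O | starting material
14 | (1R)-1-[(2S,3S)-3-acetoxy-2-(prop-1-en-2-yl)-2,3-dihydro-1-benzofuran-5-yl]ethyl (2Z)-2-methylbut-2-enoate | C=C(C)[C@@H]1Oc2ccc([C@@H](C)OC(=O)/C(C)=C\C)cc2[C@@H]1OC(C)=O | intermediate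
15 | (1R)-1-[(2S,3S)-3-acetoxy-2-(3-hydroxyprop-1-en-2-yl)-2,3-dihydro-1-benzofuran-5-yl]ethyl (2Z)-2-methylbut-2-enoate (allylic alcohol, not isolated) | C=C(CO)[C@@H]1Oc2ccc([C@@H](C)OC(=O)/C(C)=C\C)cc2[C@@H]1OC(C)=O | intermediate
16 | (1R)-1-[(2S,3S)-3-acetoxy-2-(3-oxoprop-1-en-2-yl)-2,3-dihydro-1-benzofuran-5-yl]ethyl (2Z)-2-methylbut-2-enoate | C=C(C=O)[C@@H]1Oc2ccc([C@@H](C)OC(=O)/C(C)=C\C)cc2[C@@H]1OC(C)=O | target

**Step count**
Total steps: 9. Longest linear sequence: 9 steps (from 1).

**Steps most likely to fail**

1. Step 5 (Proposed new method). The ligand may fail to discriminate the two aldehyde faces in the oxidative cyclization, so that the cis product forms with low enantiomeric purity. Fallback, setting out from 7 and rejoining the route at 11: the cyclization is run in its known racemic form (Ni(cod)2 without chiral ligand, Me2Zn, THF, 0 °C) and should give the racemic cis-alcohol F1. Kinetic resolution by lipase-catalysed transesterification (immobilised Candida antarctica lipase B or Burkholderia cepacia lipase, vinyl acetate, tert-butyl methyl ether, 30 °C) should then acetylate the (3S)-enantiomer. This follows from the empirical rule for secondary alcohols with the aryl group as the large substituent; the S descriptor arises because C2 outranks C3a. The acetate 11 is thus delivered directly, and the unreacted (2R,3R)-alcohol F2 is removed by chromatography.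

2. Step 9. The selenium ene reaction on the inductively deactivated 1,1-disubstituted alkene may be slow, allowing competing attack at other allylic C–H bonds (C2–H, angelate methyls) or incomplete and over-oxidation. Fallback, setting out from 14 and rejoining at 16: ene-type allylic chlorination (N-chlorosuccinimide, PhSeCl (10 mol %), CH2Cl2, rt) should give the allylic chloride F3. Ganem oxidation (N-methylmorpholine N-oxide, NaI (cat.), MeCN, rt) then converts the chloride into the enal 16 by N-oxide displacement and elimination.

3. Step 8. Acyl transfer may be accompanied by Z-to-E isomerization of the angeloyl unit to the tigloyl isomer. Fallback, setting out from 12 and rejoining at 14: the (Z)-alkene is built on the substrate instead of being transferred. Alcohol 12 is esterified with 2-[bis(2,2,2-trifluoroethoxy)phosphoryl]propanoic acid (DIC, DMAP (cat.), CH2Cl2, 0 °C) to the phosphonate ester F4 (mixture of epimers at the phosphorus-bearing carbon). A Still–Gennari olefination with acetaldehyde (KHMDS, 18-crown-6, THF, −78 °C) should then give the (Z)-2-methylbut-2-enoate 14 under kinetic control.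

**Further compounds**
F1 | step 5 | racemic cis-1-[3-hydroxy-2-(prop-1-en-2-yl)-2,3-dihydro-1-benzofuran-5-yl]ethan-1-one (1:1 mixture of the (2S,3S) and (2R,3R) enantiomers) | C=C(C)[C@@H]1Oc2ccc(C(C)=O)cc2[C@@H]1O.C=C(C)[C@H]1Oc2ccc(C(C)=O)cc2[C@H]1O
F2 | step 5 | 1-[(2R,3R)-3-hydroxy-2-(prop-1-en-2-yl)-2,3-dihydro-1-benzofuran-5-yl]ethan-1-one | C=C(C)[C@H]1Oc2ccc(C(C)=O)cc2[C@H]1O
F3 | step 9 | (1R)-1-[(2S,3S)-3-acetoxy-2-(3-chloroprop-1-en-2-yl)-2,3-dihydro-1-benzofuran-5-yl]ethyl (2Z)-2-methylbut-2-enoate | C=C(CCl)[C@@H]1Oc2ccc([C@@H](C)OC(=O)/C(C)=C\C)cc2[C@@H]1OC(C)=O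
F4 | step 8 | (1R)-1-[(2S,3S)-3-acetoxy-2-(prop-1-en-2-yl)-2,3-dihydro-1-benzofuran-5-yl]ethyl 2-[bis(2,2,2-trifluoroethoxy)phosphoryl]propanoate | C=C(C)[C@@H]1Oc2ccc([C@@H](C)OC(=O)C(C)P(=O)(OCC(F)(F)F)OCC(F)(F)F)cc2[C@@H]1OC(C)=O
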